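Ring locants used throughout: C1 ketone, C2 nitrogen-bearing sp2 carbon, C3 vinylic CH, C4 carbinol carbon, C5 and C6 oxirane carbons. Side-chain carbons are primed, counted from C4.
The retrosynthesis cuts C2′–C3′ of the triene (Stille coupling), then the C2–N enamide bond (copper-catalysed amidation of a C2 bromide), and finally both ring bonds of C2, namely C1–C2 and C2–C3.
The last cut is possible because C2 sits between carbonyl C1 and methine C3 of the six-membered ring and carries only a heteroatom. It can therefore enter as CBr2 across the C1=C3 enol ether of an oxirane-fused cyclopentanone, whose only enolisable α-carbon is C3 (the other, C6, belongs to the oxirane).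
Forward order: purchased cyclopentene ring, acetylide at C4, oxirane ring, C1 ketone, enol silane, cyclopropane closure and opening to the 2-bromocyclohexenone, dienamide at C2, vinylstannane, and last the triene with the C5N ring.
Stereochemistry: the one purchased centre of (S)-4-silyloxycyclopentenone sends the acetylide to the opposite face (C4), the resulting cis-diol directs the epoxidation (C5, C6), and the relay centre is then oxidised to C1. Alkene geometry comes from HWE, Takai, syn-hydrostannylation and a stereoretentive Stille coupling.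

Key step: step 7

Assumption: enantiopure (S)-4-(tert-butyldimethylsilyloxy)cyclopent-2-en-1-one is taken as a catalogue compound. All other starting materials are common catalogue items.
Convention: compounds on the Reactants line are not repeated under "Reagents that add atoms". A change of CIP descriptor at C4 along the route reflects changed substituent priorities only, never a change of geometry.

Step 1
Reactants: 1 (S)-4-(tert-butyldimethylsilyloxy)cyclopent-2-en-1-one; 2 trimethylsilylacetylene
Product: 4 (1R,4S)-4-(tert-butyldimethylsilyloxy)-1-[(trimethylsilyl)ethynyl]cyclopent-2-en-1-ol, via lithium trimethylsilylacetylide 3 (not isolated)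
Conditions: 2, n-BuLi, THF, −78 °C; then 1, −78 °C; aq. NH4Cl
Reagents that add atoms: none
Why: 1,2-Addition of a lithium acetylide to a cyclopentenone: the hard, weakly basic nucleophile attacks only the carbonyl carbon and should approach from the face opposite to the bulky silyl ether, which sets the tertiary carbinol centre (the later C4) with OH cis to OTBS, any minor diastereomer being removed by chromatography.

Step 2
Reactants: 4 (1R,4S)-4-(tert-butyldimethylsilyloxy)-1-[(trimethylsilyl)ethynyl]cyclopent-2-en-1-ol
Product: 5 (1R,4S)-1-[(trimethylsilyl)ethynyl]cyclopent-2-ene-1,4-diol (cis-diol)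
Conditions: HF·pyridine, pyridine, THF, 0 °C → rt
Reagents that add atoms: none
Why: Silyl ether cleavage with buffered HF·pyridine: the secondary O–TBS bond is cut, whereas the C(sp)–SiMe3 bond, which falls only to basic fluoride or alkoxide, and the ionisable tertiary carbinol should persist in the pyridine-buffered medium, and no stereocentre is touched.

Step 3
Reactants: 5 (1R,4S)-1-[(trimethylsilyl)ethynyl]cyclopent-2-ene-1,4-diol
Product: 6 (1S,2S,3S,4S)-2,3-epoxy-1-[(trimethylsilyl)ethynyl]cyclopentane-1,4-diol (both hydroxyls and the oxirane oxygen on one face)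
Conditions: VO(acac)2 (cat.), t-BuOOH (decane), CH2Cl2, 0 °C → rt
Reagents that add atoms: tert-butyl hydroperoxide, CC(C)(C)OO
Why: Hydroxyl-directed vanadium-catalysed epoxidation of an allylic alcohol: both hydroxyls stand on the same face of the ring and bind the vanadium alkylperoxide, so oxygen should be delivered to that face only, which sets C5 and C6 syn to the C4 hydroxyl, while the silylalkyne is inert to the reagent.

Step 4
Reactants: 6 (1S,2S,3S,4S)-2,3-epoxy-1-[(trimethylsilyl)ethynyl]cyclopentane-1,4-diol
Product: 7 (2R,3S,4S)-2,3-epoxy-4-hydroxy-4-[(trimethylsilyl)ethynyl]cyclopentan-1-one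
Conditions: Dess–Martin periodinane, CH2Cl2, 0 °C → rt
Reagents that add atoms: none
Why: Dess–Martin oxidation: only the secondary carbinol can be oxidised, the relay stereocentre thereby becomes the C1 carbonyl, and the nearly neutral medium should spare the oxirane and avoid retro-aldol cleavage or dehydration of the β-hydroxy ketone.

Step 5
Reactants: 7 (2R,3S,4S)-2,3-epoxy-4-hydroxy-4-[(trimethylsilyl)ethynyl]cyclopentan-1-one
Product: 8 (2R,3S,4S)-2,3-epoxy-4-(triethylsilyloxy)-4-[(trimethylsilyl)ethynyl]cyclopentan-1-one
Conditions: TESOTf, 2,6-lutidine, CH2Cl2, −78 → 0 °C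
Reagents that add atoms: triethylsilyl trifluoromethanesulfonate, CC[Si](CC)(CC)OS(=O)(=O)C(F)(F)F
Why: O-Silylation of a hindered tertiary alcohol with a silyl triflate and a non-nucleophilic pyridine base, which removes the free β-hydroxyl (and with it the retro-aldol path that would scramble C4) before any strong base is used.

Step 6
Reactants: 8 (2R,3S,4S)-2,3-epoxy-4-(triethylsilyloxy)-4-[(trimethylsilyl)ethynyl]cyclopentan-1-one
Product: 9 (3S,4S,5R)-4,5-epoxy-3-(triethylsilyloxy)-1-(trimethylsilyloxy)-3-[(trimethylsilyl)ethynyl]cyclopent-1-ene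
Conditions: LiHMDS added to 8 and TMSCl, THF, −78 °C; Et3N, cold aq. NaHCO3/pentane work-up; used without chromatography
Reagents that add atoms: chlorotrimethylsilane, C[Si](C)(C)Cl
Why: Kinetic enolisation with internal silyl quench: the amide base can remove a proton only from the C3 methylene, because the other α-carbon C6 belongs to the oxirane and its enolate would be an intolerably strained alkylidene oxirane, and trapping at −78 °C as the enolate forms should outrun β-elimination of the silyloxy group.

Step 7
Reactants: 9 (3S,4S,5R)-4,5-epoxy-3-(triethylsilyloxy)-1-(trimethylsilyloxy)-3-[(trimethylsilyl)ethynyl]cyclopent-1-ene; 10 bromoform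
Product: 12 (4S,5S,6R)-2-bromo-5,6-epoxy-4-(triethylsilyloxy)-4-[(trimethylsilyl)ethynyl]cyclohex-2-en-1-one, via dibromocyclopropane adduct 11 (not isolated)
Conditions: CHBr3, KOt-Bu (excess, in portions), pentane, −30 °C → rt
Reagents that add atoms: none
Why: tert-Butoxide removes HBr from bromoform by α-elimination and the dibromocarbene adds in a concerted cheletropic [2+1] manner to the electron-rich C1=C3 enol ether, which forms C1–C2 and C2–C3 and closes the cyclopropane of 11. In this strained 1-silyloxy-6,6-dibromobicyclo[3.1.0]hexane the endo C–Br bond ionises while the shared C1–C3 bond opens in the disrotatory sense allowed by the Woodward–Hoffmann–DePuy rule, pushed by the silyloxy oxygen, and loss of the silyl group from the resulting oxocarbenium/allyl cation leaves the C1 ketone and the C2(Br)=C3 alkene. The closest known reaction type is the dihalocarbene ring enlargement of cyclic silyl enol ethers to 2-halocycloalk-2-enones, which runs especially easily from five- to six-membered rings. The three-membered ring is thus closed by [2+1] cycloaddition, and the six-membered ring is not closed by a cyclisation but arises from the five-membered one when the zero-atom bridge of the bicycle is cut. No stereocentre is created that survives, since both cyclopropane centres become sp2, so the face of attack (expected opposite to oxirane and OTES) does not matter and C4, C5 and C6 are spectators. The step needs site selectivity for the enol ether over the silylalkyne, secured by the far higher nucleophilicity of the former, regiochemistry of insertion, fixed by the only possible enol ether made in step 6, and survival of the oxirane and silicon groups, helped by adding the base in portions to a pentane suspension so that bromoform consumes it and by letting its excess trap Me3SiBr as t-BuOSiMe3.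

Step 8
Reactants: 13 cyclohexanecarboxaldehyde; 14 triethyl (E)-4-phosphonocrotonate
Product: 15 ethyl (2E,4E)-5-cyclohexylpenta-2,4-dienoate
Conditions: LiOH·H2O, 4 Å MS, THF, reflux
Reagents that add atoms: none
Why: Vinylogous Horner–Wadsworth–Emmons olefination: the stabilised phosphonate anion adds reversibly to the α-branched aldehyde and should collapse to the E alkene, the crotonate double bond keeping its E geometry.

Step 9
Reactants: 15 ethyl (2E,4E)-5-cyclohexylpenta-2,4-dienoate
Product: 16 (2E,4E)-5-cyclohexylpenta-2,4-dienamide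
Conditions: AlMe3, NH4Cl, toluene, 0 → 50 °C; aq. HCl
Reagents that add atoms: ammonium chloride, [NH4+].[Cl-]
Why: Weinreb-type aminolysis: the aluminium amide made from AlMe3 and NH4Cl attacks the ester carbonyl directly, so the primary amide should form without conjugate addition to the diene and without isomerisation.

Step 10
Reactants: 12 (4S,5S,6R)-2-bromo-5,6-epoxy-4-(triethylsilyloxy)-4-[(trimethylsilyl)ethynyl]cyclohex-2-en-1-one; 16 (2E,4E)-5-cyclohexylpenta-2,4-dienamide
Product: 17 (2E,4E)-5-cyclohexyl-N-{(4S,5S,6R)-5,6-epoxy-1-oxo-4-(triethylsilyloxy)-4-[(trimethylsilyl)ethynyl]cyclohex-2-en-2-yl}penta-2,4-dienamide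
Conditions: CuI (cat.), N,N′-dimethylethylenediamine (cat.), K2CO3, toluene, 90 °C
Reagents that add atoms: none
Why: Copper-catalysed vinylic amidation (Goldberg-type coupling with a diamine ligand): the copper(I) amidate of 16 should substitute the carbonyl-activated C2–Br bond with the ring alkene held in place, and the sparingly soluble carbonate in toluene finds no enolisable hydrogen in 12 and should leave oxirane, silyl ether and silylalkyne alone.

Step 11
Reactants: 17 (2E,4E)-5-cyclohexyl-N-{(4S,5S,6R)-5,6-epoxy-1-oxo-4-(triethylsilyloxy)-4-[(trimethylsilyl)ethynyl]cyclohex-2-en-2-yl}penta-2,4-dienamide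
Product: 18 (2E,4E)-5-cyclohexyl-N-[(4S,5S,6R)-5,6-epoxy-4-ethynyl-4-hydroxy-1-oxocyclohex-2-en-2-yl]penta-2,4-dienamide
Conditions: TBAF, AcOH, THF, 0 °C → rt
Reagents that add atoms: none
Why: Fluoride-induced desilylation buffered with acetic acid: fluoride attacks both the alkynyl SiMe3 and the O–SiEt3 group, and the buffer keeps the medium from becoming basic enough to harm the epoxy ketone, so that no deprotection is left for the polyene stage.

Step 12
Reactants: 18 (2E,4E)-5-cyclohexyl-N-[(4S,5S,6R)-5,6-epoxy-4-ethynyl-4-hydroxy-1-oxocyclohex-2-en-2-yl]penta-2,4-dienamide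
Product: 19 (2E,4E)-5-cyclohexyl-N-{(4S,5S,6R)-5,6-epoxy-4-hydroxy-1-oxo-4-[(E)-2-(tributylstannyl)ethenyl]cyclohex-2-en-2-yl}penta-2,4-dienamide
Conditions: Bu3SnH (slow addition), PdCl2(PPh3)2 (cat.), THF, 0 °C
Reagents that add atoms: tributyltin hydride, CCCC[SnH](CCCC)CCCC
Why: Palladium-catalysed syn-hydrostannylation of a terminal alkyne: the fully substituted propargylic carbon C4 should push tin to the terminal carbon and syn addition gives the E alkene, while slow addition of the hydride lets the fast alkyne reaction outrun reduction of the hindered, amide-substituted enone.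

Step 13
Reactants: 20 ethyl (E)-4-oxobut-2-enoate; 21 iodoform
Product: 22 ethyl (2E,4E)-5-iodopenta-2,4-dienoate
Conditions: CrCl2, CHI3, THF, 0 °C
Reagents that add atoms: none
Why: Takai olefination: the geminal dichromium species from iodoform and CrCl2 adds chemoselectively to the aldehyde and should eliminate to the E vinyl iodide, the enoate being untouched.

Step 14
Reactants: 22 ethyl (2E,4E)-5-iodopenta-2,4-dienoate
Product: 23 (2E,4E)-5-iodopenta-2,4-dienoic acid
Conditions: LiOH, THF–H2O, rt; aq. HCl
Reagents that add atoms: lithium hydroxide, [Li+].[OH-]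
Why: Saponification of an ethyl ester under mild conditions, to which the vinyl iodide and the diene geometry are indifferent.

Step 15
Reactants: 24 cyclopentane-1,3-dione
Product: 25 3-hydroxy-2-nitrocyclopent-2-en-1-one (enol form of 2-nitrocyclopentane-1,3-dione)
Conditions: fuming HNO3, CH2Cl2, 0 °C
Reagents that add atoms: nitric acid, O[N+](=O)[O-]
Why: Electrophilic nitration of a fully enolised cyclic 1,3-dione, whose only nucleophilic carbon is C2.

Step 16
Reactants: 25 3-hydroxy-2-nitrocyclopent-2-en-1-one
Product: 26 2-amino-3-hydroxycyclopent-2-en-1-one hydrochloride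
Conditions: H2 (1 atm), Pd/C, HCl, MeOH, rt
Reagents that add atoms: hydrogen chloride, Cl
Why: Catalytic hydrogenation of a nitro group, run in acid so that the air-sensitive aminoreductone is caught as its stable hydrochloride while the vinylogous-acid C=C bond is not reduced.

Step 17
Reactants: 23 (2E,4E)-5-iodopenta-2,4-dienoic acid; 26 2-amino-3-hydroxycyclopent-2-en-1-one hydrochloride
Product: 27 (2E,4E)-N-(2-hydroxy-5-oxocyclopent-1-en-1-yl)-5-iodopenta-2,4-dienamide
Conditions: EDC·HCl, HOBt, i-Pr2NEt, DMF, 0 °C → rt
Reagents that add atoms: none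
Why: Carbodiimide/HOBt amide coupling: the liberated amine is acylated at nitrogen, any O-acyl isomer being expected to migrate to the more stable amide, and the conditions leave the iododiene unchanged.

Step 18
Reactants: 19 (2E,4E)-5-cyclohexyl-N-{(4S,5S,6R)-5,6-epoxy-4-hydroxy-1-oxo-4-[(E)-2-(tributylstannyl)ethenyl]cyclohex-2-en-2-yl}penta-2,4-dienamide; 27 (2E,4E)-N-(2-hydroxy-5-oxocyclopent-1-en-1-yl)-5-iodopenta-2,4-dienamide
Product: 28 (2E,4E)-5-cyclohexyl-N-[(4R,5S,6R)-5,6-epoxy-4-hydroxy-4-{(1E,3E,5E)-7-[(2-hydroxy-5-oxocyclopent-1-en-1-yl)amino]-7-oxohepta-1,3,5-trien-1-yl}-1-oxocyclohex-2-en-2-yl]penta-2,4-dienamide (CNP0111189.1)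
Conditions: PdCl2(MeCN)2 (cat.), DMF, rt, dark
Reagents that add atoms: none
Why: Stille coupling under ligand-free palladium(II) precatalysis at room temperature: both alkenyl partners couple with retention of geometry to give the all-E triene, and the neutral conditions tolerate the free carbinol, the oxirane, both amides and the enol.

Compound list
1 | (S)-4-(tert-butyldimethylsilyloxy)cyclopent-2-en-1-one | O=C1C=C[C@@H](O[Si](C)(C)C(C)(C)C)C1 | starting material
2 | trimethylsilylacetylene | C#C[Si](C)(C)C | starting material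
3 | lithium trimethylsilylacetylide | [Li]C#C[Si](C)(C)C | intermediate
4 | (1R,4S)-4-(tert-butyldimethylsilyloxy)-1-[(trimethylsilyl)ethynyl]cyclopent-2-en-1-ol | O[C@@]1(C#C[Si](C)(C)C)C=C[C@@H](O[Si](C)(C)C(C)(C)C)C1 | intermediate
5 | (1R,4S)-1-[(trimethylsilyl)ethynyl]cyclopent-2-ene-1,4-diol | O[C@@]1(C#C[Si](C)(C)C)C=C[C@@H](O)C1 | intermediate
6 | (1S,2S,3S,4S)-2,3-epoxy-1-[(trimethylsilyl)ethynyl]cyclopentane-1,4-diol | O[C@@]1(C#C[Si](C)(C)C)[C@H]2O[C@H]2[C@@H](O)C1 | intermediate
7 | (2R,3S,4S)-2,3-epoxy-4-hydroxy-4-[(trimethylsilyl)ethynyl]cyclopentan-1-one | O[C@@]1(C#C[Si](C)(C)C)[C@H]2O[C@H]2C(=O)C1 | intermediate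
8 | (2R,3S,4S)-2,3-epoxy-4-(triethylsilyloxy)-4-[(trimethylsilyl)ethynyl]cyclopentan-1-one | CC[Si](CC)(CC)O[C@@]1(C#C[Si](C)(C)C)[C@H]2O[C@H]2C(=O)C1 | intermediate
9 | (3S,4S,5R)-4,5-epoxy-3-(triethylsilyloxy)-1-(trimethylsilyloxy)-3-[(trimethylsilyl)ethynyl]cyclopent-1-ene | C[Si](C)(C)OC1=C[C@](O[Si](CC)(CC)CC)(C#C[Si](C)(C)C)[C@H]2O[C@@H]12 | intermediate
10 | bromoform | BrC(Br)Br | starting material
11 | dibromocyclopropane adduct of 9 (CBr2 bridging C1 and C3 on the face opposite to oxirane and OTES) | C[Si](C)(C)O[C@]12[C@H](C1(Br)Br)[C@](O[Si](CC)(CC)CC)(C#C[Si](C)(C)C)[C@H]3O[C@@H]23 | intermediate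
12 | (4S,5S,6R)-2-bromo-5,6-epoxy-4-(triethylsilyloxy)-4-[(trimethylsilyl)ethynyl]cyclohex-2-en-1-one | BrC1=C[C@](O[Si](CC)(CC)CC)(C#C[Si](C)(C)C)[C@H]2O[C@H]2C1=O | intermediate
13 | cyclohexanecarboxaldehyde | O=CC1CCCCC1 | starting material
14 | triethyl (E)-4-phosphonocrotonate | CCOC(=O)/C=C/CP(=O)(OCC)OCC | starting material
15 | ethyl (2E,4E)-5-cyclohexylpenta-2,4-dienoate | CCOC(=O)/C=C/C=C/C1CCCCC1 | intermediate
16 | (2E,4E)-5-cyclohexylpenta-2,4-dienamide | NC(=O)/C=C/C=C/C1CCCCC1 | intermediate
17 | C2 dienamide of the silyl-protected epoxycyclohexenone (4S,5S,6R) | O=C(/C=C/C=C/C1CCCCC1)NC1=C[C@](O[Si](CC)(CC)CC)(C#C[Si](C)(C)C)[C@H]2O[C@H]2C1=O | intermediate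
18 | 4-ethynyl-4-hydroxy epoxycyclohexenone dienamide (4S,5S,6R) | O=C(/C=C/C=C/C1CCCCC1)NC1=C[C@](O)(C#C)[C@H]2O[C@H]2C1=O | intermediate
19 | (E)-vinylstannane of 18 (4S,5S,6R) | O=C(/C=C/C=C/C1CCCCC1)NC1=C[C@](O)(/C=C/[Sn](CCCC)(CCCC)CCCC)[C@H]2O[C@H]2C1=O | intermediate
20 | ethyl (E)-4-oxobut-2-enoate | CCOC(=O)/C=C/C=O | starting material
21 | iodoform | IC(I)I | starting material
22 | ethyl (2E,4E)-5-iodopenta-2,4-dienoate | CCOC(=O)/C=C/C=C/I | intermediate
23 | (2E,4E)-5-iodopenta-2,4-dienoic acid | OC(=O)/C=C/C=C/I | intermediate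
24 | cyclopentane-1,3-dione | O=C1CCC(=O)C1 | starting material
25 | 3-hydroxy-2-nitrocyclopent-2-en-1-one | O=C1CCC(O)=C1[N+](=O)[O-] | intermediate
26 | 2-amino-3-hydroxycyclopent-2-en-1-one hydrochloride | Cl.NC1=C(O)CCC1=O | intermediate
27 | (2E,4E)-N-(2-hydroxy-5-oxocyclopent-1-en-1-yl)-5-iodopenta-2,4-dienamide | I/C=C/C=C/C(=O)NC1=C(O)CCC1=O | intermediate
28 | CNP0111189.1, (4R,5S,6R) | O=C(/C=C/C=C/C1CCCCC1)NC1=C[C@](O)(/C=C/C=C/C=C/C(=O)NC2=C(O)CCC2=O)[C@H]2O[C@H]2C1=O | target

Total step count: 18.
Longest linear sequence: 11 steps from 1 (steps 1–7, 10, 11, 12 and 18).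

Steps most likely to fail

1. Step 7.
- What may go wrong: tert-butoxide may attack the O–SiMe3 bond and release the enolate, which can then β-eliminate. Carbene transfer may be sluggish, because the enol ether is flanked by a quaternary carbon and deactivated by two allylic C–O bonds. The adduct may be reluctant to ionise, or the oxirane may be opened by bromosilane.
- Fallback: it sets out from 9 and inserts C2 as CH2 instead, placing the halogen afterwards. Furukawa cyclopropanation (Et2Zn, CH2I2, toluene, 0 °C) should give the siloxycyclopropane F1. Saegusa-type oxidative ring enlargement with FeCl3 in DMF cuts the shared C1–C3 bond to the 3-chloro ketone F2. NaOAc in MeOH removes HCl to give the enone F3, and Johnson iodination (I2, pyridine, CH2Cl2) gives the 2-iodoenone F4.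
- Return: F4 replaces 12 under the conditions of step 10, and the route is rejoined at 17.

2. Step 10.
- What may go wrong: the epoxy bromoenone may decay thermally or under base before the C–N bond forms. The diamine ligand may add to the enone in conjugate fashion. The alkynyl silyl group may be lost, followed by copper acetylide chemistry.
- Fallback: it sets out from 12 and brings in nitrogen as an ammonia surrogate, with acylation afterwards. Palladium-catalysed coupling with benzophenone imine (Pd2(dba)3, BINAP, Cs2CO3, toluene, 80 °C) should give the N-(diphenylmethylene)aminoenone F5. Citric acid in THF–H2O then frees the 2-aminoenone F6.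
- Acyl partner: ester 15 is saponified (LiOH) to (2E,4E)-5-cyclohexylpenta-2,4-dienoic acid F7, which is converted with oxalyl chloride and catalytic DMF into the acid chloride F8.
- Return: acylation of F6 with F8 (pyridine, CH2Cl2, 0 °C) rejoins the route at 17.

3. Step 12.
- What may go wrong: the palladium/tin hydride system may reduce the enone in conjugate fashion or open the α,β-epoxy ketone reductively. Regiocontrol of tin delivery may be poor.
- Fallback: it sets out from 18, avoids tin hydride and bypasses 19. Sonogashira coupling of 18 with 27 (PdCl2(PPh3)2, CuI, Et3N, THF, rt) should give the dienyne F9. Ruthenium-catalysed trans-hydrosilylation ([Cp*Ru(MeCN)3]PF6, (EtO)3SiH, CH2Cl2) should then give the triethoxysilyl triene F10, in which C4 and the dienyl chain are trans.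
- Return: protodesilylation with AgF in THF–MeOH–H2O, with retention of geometry, rejoins the route at 28.

Further compounds
F1 | step 7 | siloxycyclopropane (CH2 bridging C1 and C3 of 9) | C[Si](C)(C)O[C@]12[C@H](C1)[C@](O[Si](CC)(CC)CC)(C#C[Si](C)(C)C)[C@H]3O[C@@H]23
F2 | step 7 | 3-chloro-5,6-epoxy-4-(triethylsilyloxy)-4-[(trimethylsilyl)ethynyl]cyclohexan-1-one (C3 epimers) | C1C(Cl)[C@](O[Si](CC)(CC)CC)(C#C[Si](C)(C)C)[C@H]2O[C@H]2C1=O
F3 | step 7 | (4S,5S,6R)-5,6-epoxy-4-(triethylsilyloxy)-4-[(trimethylsilyl)ethynyl]cyclohex-2-en-1-one | C1=C[C@](O[Si](CC)(CC)CC)(C#C[Si](C)(C)C)[C@H]2O[C@H]2C1=O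
F4 | step 7 | (4S,5S,6R)-5,6-epoxy-2-iodo-4-(triethylsilyloxy)-4-[(trimethylsilyl)ethynyl]cyclohex-2-en-1-one | IC1=C[C@](O[Si](CC)(CC)CC)(C#C[Si](C)(C)C)[C@H]2O[C@H]2C1=O
F5 | step 10 | 2-[(diphenylmethylene)amino] analogue of 12 | C(=NC1=C[C@](O[Si](CC)(CC)CC)(C#C[Si](C)(C)C)[C@H]2O[C@H]2C1=O)(c1ccccc1)c1ccccc1
F6 | step 10 | 2-amino-5,6-epoxy-4-(triethylsilyloxy)-4-[(trimethylsilyl)ethynyl]cyclohex-2-en-1-one | NC1=C[C@](O[Si](CC)(CC)CC)(C#C[Si](C)(C)C)[C@H]2O[C@H]2C1=O
F7 | step 10 | (2E,4E)-5-cyclohexylpenta-2,4-dienoic acid | OC(=O)/C=C/C=C/C1CCCCC1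
F8 | step 10 | (2E,4E)-5-cyclohexylpenta-2,4-dienoyl chloride | ClC(=O)/C=C/C=C/C1CCCCC1
F9 | step 12 | 1′,2′-didehydro analogue of 28 (dienyne) | O=C(/C=C/C=C/C1CCCCC1)NC1=C[C@](O)(C#C/C=C/C=C/C(=O)NC2=C(O)CCC2=O)[C@H]2O[C@H]2C1=O
F10 | step 12 | 2′-(triethoxysilyl) analogue of 28 | O=C(/C=C/C=C/C1CCCCC1)NC1=C[C@](O)(/C=C(/C=C/C=C/C(=O)NC2=C(O)CCC2=O)[Si](OCC)(OCC)OCC)[C@H]2O[C@H]2C1=O
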